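**Retrosynthetic overview**

1. The last skeletal bond cut is the glycerol C–C bond next to ring C: an Evans syn aldol of the ring B aryloxyacetyl imide with O-benzylvanillin, followed by reductive removal of the auxiliary, gives the threo (R,R) arylglycerol ether on the ring B oxygen.
2. The only ring to be built, the tetrahydrofuran (O1, C2 with the ring B aryl, C3 with C9H2OH, C4 the tertiary carbinol with the ring A benzyl C7, C5), is opened at O1–C2. C2 is para-hydroxybenzylic to ring B, so an acyclic triol with a free ring B phenol should close through its para-quinone methide.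
3. The strategy rests on the chain C5–C4(OH)–C3–C9, which is the four-carbon chain of (S)-malic acid with C4 as its carbinol carbon. The C3–CH2(ring B) bond comes from anti alkylation of the malate dianion, the C4–C7(ring A) bond from retentive alkylation of the cis pivalaldehyde dioxolanone, and LiAlH4 then frees the triol.
4. Ring order: rings A, B and C are bought as vanillin-type arenes; the tetrahydrofuran is formed in step 10 and no other ring is made.

Key step: step 10

Labels used: tetrahydrofuran atoms as above; the glycerol carbons are G1 (benzylic, on ring C), G2 (bearing the ring B oxygen) and G3 (CH2OH). The target is 2S,3R,4S in the ring and G1 R, G2 R.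
Assumption: the minor diastereomers of steps 4, 6, 10 and 14 can be removed by chromatography or crystallisation.

**Route**

Step 1
Reactants: 1 vanillyl alcohol (4-hydroxy-3-methoxybenzyl alcohol)
Product: 2 4-(allyloxy)-3-methoxybenzyl alcohol
Conditions: allyl bromide, K2CO3, acetone, reflux
Reagents that add atoms: allyl bromide, C=CCBr
Why: Williamson etherification, in which carbonate deprotonates only the phenol so that the benzylic alcohol stays free; allyl is chosen for ring B because it survives hydroxide, acid, amide bases and LiAlH4 and is later removed without touching a benzyl ether.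

Step 2
Reactants: 2 4-(allyloxy)-3-methoxybenzyl alcohol
Product: 3 4-(allyloxy)-3-methoxybenzyl bromide (ring B bromide)
Conditions: PBr3, Et2O, 0 °C; used directly
Reagents that add atoms: phosphorus tribromide, BrP(Br)Br
Why: Conversion of an electron-rich benzylic alcohol into the bromide through its phosphite ester, a substitution that is fast at 0 °C and leaves the allyl ether untouched.

Step 3
Reactants: 4 4-(benzyloxy)-3-methoxybenzyl alcohol
Product: 5 4-(benzyloxy)-3-methoxybenzyl bromide (ring A bromide)
Conditions: PBr3, Et2O, 0 °C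
Reagents that add atoms: phosphorus tribromide, BrP(Br)Br
Why: The same benzylic alcohol to bromide substitution as in step 2, giving a known crystalline alkylating agent.

Step 4
Reactants: 6 dimethyl (S)-malate (dimethyl L-malate); 3 ring B bromide
Product: 8 dimethyl (2S,3R)-3-[4-(allyloxy)-3-methoxybenzyl]-2-hydroxysuccinate, via dilithium alkoxide enolate 7 (not isolated)
Conditions: LiN(SiMe3)2 (2.2 equiv), THF, −78 to −20 °C; then 3, −78 to −10 °C; dilute aq. HCl
Reagents that add atoms: none
Why: Fráter–Seebach alkylation, in which the lithium-chelated alkoxide enolate is attacked on the face anti to the C2 oxygen, so the new centre is set anti (3R) by the malate carbinol centre, which itself is unchanged.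

Step 5
Reactants: 8 dimethyl (2S,3R)-3-[4-(allyloxy)-3-methoxybenzyl]-2-hydroxysuccinate
Product: 9 (2S,3R)-3-[4-(allyloxy)-3-methoxybenzyl]-2-hydroxysuccinic acid
Conditions: KOH, MeOH/H2O, rt; then aq. HCl
Reagents that add atoms: potassium hydroxide, [K+].[OH-]
Why: Saponification of both methyl esters at room temperature, under which the aryl allyl ether is stable and the carboxylate formed first protects C3 from epimerisation.

Step 6
Reactants: 9 (2S,3R)-3-[4-(allyloxy)-3-methoxybenzyl]-2-hydroxysuccinic acid; 10 pivalaldehyde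
Product: 11 (2R)-3-[4-(allyloxy)-3-methoxyphenyl]-2-[(2S,4S)-2-tert-butyl-5-oxo-1,3-dioxolan-4-yl]propanoic acid (cis dioxolanone)
Conditions: TsOH·H2O (cat.), H2SO4 (cat.), pentane, reflux, water separator; cis isomer crystallised
Reagents that add atoms: none
Why: Acid-catalysed acetalisation of the α-hydroxy acid (Seebach dioxolanone formation), where the five-membered acylal is preferred over the six-membered one from the β-carboxyl and the 2,4-cis isomer, whose new acetal centre is S, is the thermodynamic product.

Step 7
Reactants: 11 cis dioxolanone acid; 5 ring A bromide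
Product: 13 (2R)-3-[4-(allyloxy)-3-methoxyphenyl]-2-{(2S,4S)-4-[4-(benzyloxy)-3-methoxybenzyl]-2-tert-butyl-5-oxo-1,3-dioxolan-4-yl}propanoic acid, via dilithium enolate carboxylate 12 (not isolated)
Conditions: LiN(SiMe3)2 (2.3 equiv), THF, −78 °C; then 5, −78 to −30 °C; dilute aq. HCl
Reagents that add atoms: none
Why: Alkylation of a dioxolanone enolate with self-regeneration of the stereocentre: the enolate keeps only the acetal centre, the benzyl bromide adds anti to tert-butyl, and the new C–C bond therefore takes the place of the former C–H with retention, giving the quaternary centre that becomes C4 (S).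

Step 8
Reactants: 13 dibenzylated dioxolanone acid
Product: 14 (2S,3S)-3-[4-(allyloxy)-3-methoxybenzyl]-2-[4-(benzyloxy)-3-methoxybenzyl]butane-1,2,4-triol
Conditions: LiAlH4, THF, 0 °C to reflux; H2O work-up
Reagents that add atoms: none
Why: Hydride reduction of the carboxylic acid and of the dioxolanone carbonyl, the acylal collapsing to the tertiary alkoxide and pivalaldehyde (reduced in turn), which leaves both stereocentres and both aryl ethers untouched.

Step 9
Reactants: 14 allyl-protected triol
Product: 15 (2S,3S)-2-[4-(benzyloxy)-3-methoxybenzyl]-3-(4-hydroxy-3-methoxybenzyl)butane-1,2,4-triol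
Conditions: Pd(PPh3)4 (5 mol %), morpholine, THF, rt
Reagents that add atoms: none
Why: Tsuji–Trost deallylation, in which zerovalent palladium ionises the aryl allyl ether and morpholine traps the allyl fragment, freeing only the ring B phenol while the ring A benzyl ether is inert.

Step 10
Reactants: 15 acyclic triol with free ring B phenol
Product: 17 (2S,3R,4S)-4-[4-(benzyloxy)-3-methoxybenzyl]-2-(4-hydroxy-3-methoxyphenyl)-3-(hydroxymethyl)tetrahydrofuran-4-ol, via ring B quinone methide 16 (not isolated)
Conditions: Ag2O (1.2 equiv), CH2Cl2, 4 Å molecular sieves, rt, dark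
Reagents that add atoms: none
Why: Ag2O removes two electrons and two protons from the only free phenol (ring B) to give the para-quinone methide 16, whose exocyclic carbon is C2; the C5 hydroxyl adds to C2 in conjugate fashion and ring B rearomatises, forming the O1–C2 bond. The closest known reaction type is the silver oxide oxidation of 4-alkyl-2-methoxyphenols to para-quinone methides with intramolecular capture by an alcohol. The tetrahydrofuran closes in the 5-exo-trig mode, since the methide double bond between C2 and the ring B ipso carbon lies outside the new ring. The new stereocentre C2 is controlled by C3: in the envelope transition state the quinone methide ring sits pseudo-equatorial and trans to the C3 hydroxymethyl group, and any cis isomer can equilibrate by reversible ionisation of the para-hydroxybenzylic ether, so the 2,3-trans (2S) isomer should prevail. The step needs chemoselectivity between two electron-rich arenes and three hydroxyls: ring A cannot give a quinone methide because its phenol is benzylated, and the C4 and C9 hydroxyls could only close oxetanes, so only O5 reaches C2. Near-stoichiometric oxidant is used so that the product phenol is not oxidised a second time at C2.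

Step 11
Reactants: 18 (S)-4-benzyl-2-oxazolidinone; 19 bromoacetyl bromide
Product: 21 (S)-4-benzyl-3-(bromoacetyl)-2-oxazolidinone, via N-lithio oxazolidinone 20 (not isolated)
Conditions: n-BuLi, THF, −78 °C; then 19, −78 °C
Reagents that add atoms: none
Why: N-acylation of the lithiated oxazolidinone by the acyl bromide, which is far more electrophilic than the alkyl bromide at −78 °C.

Step 12
Reactants: 17 tetrahydrofuran phenol; 21 bromoacetyl imide
Product: 22 ring B aryloxyacetyl imide (17 with its phenol oxygen bound to CH2C(=O)N of the (S)-4-benzyl-2-oxazolidinone)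
Conditions: K2CO3, acetone, rt
Reagents that add atoms: none
Why: Williamson etherification at an α-halo imide, where only the phenol is ionised by carbonate and the activated primary bromide is displaced much faster than the two alcohols could react.

Step 13
Reactants: 22 ring B aryloxyacetyl imide
Product: 23 bis(triethylsilyl) ether of 22 (Et3Si on the C4 and C9 oxygens)
Conditions: Et3SiOTf, 2,6-lutidine, CH2Cl2, −78 to 0 °C
Reagents that add atoms: triethylsilyl triflate, CC[Si](CC)(CC)OS(=O)(=O)C(F)(F)F
Why: Silylation with a silyl triflate and a hindered base, which caps the primary and also the tertiary hydroxyl so that neither consumes the boron triflate in the next step.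

Step 14
Reactants: 23 bis(triethylsilyl) imide; 24 4-(benzyloxy)-3-methoxybenzaldehyde (O-benzylvanillin)
Product: 27 syn aldol adduct (2S,3R in the acyl chain; G2 and G1 set), via Z boron enolate 25 (not isolated), via boron aldolate 26 (not isolated)
Conditions: Bu2BOTf, iPr2NEt, CH2Cl2, −78 to 0 °C; then 24, −78 to 0 °C; pH 7 buffer, MeOH, H2O2, 0 °C
Reagents that add atoms: none
Why: Evans syn aldol, in which the Z(O) dibutylboron enolate of the aryloxyacetyl imide reacts through a Zimmerman–Traxler chair on the face away from the auxiliary benzyl group, so the (S)-auxiliary sets G2 and G1 syn with the configuration that becomes R,R (threo) after step 15.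

Step 15
Reactants: 27 syn aldol adduct
Product: 28 bis(triethylsilyl) G1,G3-diol (G1 R, G2 R)
Conditions: LiBH4, THF, H2O (1 equiv), 0 °C
Reagents that add atoms: none
Why: Reductive cleavage of the N-acyl oxazolidinone by borohydride at the exocyclic carbonyl, which turns it into the G3 hydroxymethyl group without touching G1 or G2 and releases the auxiliary.

Step 16
Reactants: 28 bis(triethylsilyl) diol
Product: 29 dibenzyl ether of the target (ring A and ring C phenols benzylated)
Conditions: Bu4NF, THF, 0 °C to rt
Reagents that add atoms: none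
Why: Fluoride-driven cleavage of the primary and tertiary triethylsilyl ethers through pentacoordinate silicon, under which no other group in the molecule is labile.

Step 17
Reactants: 29 dibenzyl ether of the target
Product: 30 target CNP0391650.2
Conditions: H2 (1 atm), 10 % Pd/C, EtOAc/MeOH, rt, stopped at full conversion
Reagents that add atoms: none
Why: Catalytic hydrogenolysis of the two aryl benzyl ethers, which under neutral conditions is much faster than cleavage of the benzylic alcohol at G1 or of the benzylic ring ether at C2.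

**Compound list**

1 | vanillyl alcohol | COc1cc(CO)ccc1O | starting material
2 | 4-(allyloxy)-3-methoxybenzyl alcohol | COc1cc(CO)ccc1OCC=C | intermediate
3 | 4-(allyloxy)-3-methoxybenzyl bromide | COc1cc(CBr)ccc1OCC=C | intermediate
4 | 4-(benzyloxy)-3-methoxybenzyl alcohol | COc1cc(CO)ccc1OCc1ccccc1 | starting material
5 | 4-(benzyloxy)-3-methoxybenzyl bromide | COc1cc(CBr)ccc1OCc1ccccc1 | intermediate
6 | dimethyl (S)-malate | COC(=O)C[C@H](O)C(=O)OC | starting material
7 | dilithium alkoxide enolate of 6 | [Li+].[Li+].COC([O-])=C[C@H]([O-])C(=O)OC | intermediate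
8 | dimethyl (2S,3R)-3-[4-(allyloxy)-3-methoxybenzyl]-2-hydroxysuccinate | COC(=O)[C@@H](O)[C@@H](Cc1ccc(OCC=C)c(OC)c1)C(=O)OC | intermediate
9 | (2S,3R)-3-[4-(allyloxy)-3-methoxybenzyl]-2-hydroxysuccinic acid | OC(=O)[C@@H](O)[C@@H](Cc1ccc(OCC=C)c(OC)c1)C(=O)O | intermediate
10 | pivalaldehyde | CC(C)(C)C=O | starting material
11 | (2R)-3-[4-(allyloxy)-3-methoxyphenyl]-2-[(2S,4S)-2-tert-butyl-5-oxo-1,3-dioxolan-4-yl]propanoic acid | CC(C)(C)[C@H]1O[C@@H]([C@@H](Cc2ccc(OCC=C)c(OC)c2)C(=O)O)C(=O)O1 | intermediate
12 | dilithium enolate carboxylate of 11 | [Li+].[Li+].CC(C)(C)[C@H]1OC([C@@H](Cc2ccc(OCC=C)c(OC)c2)C([O-])=O)=C([O-])O1 | intermediate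
13 | (2R)-3-[4-(allyloxy)-3-methoxyphenyl]-2-{(2S,4S)-4-[4-(benzyloxy)-3-methoxybenzyl]-2-tert-butyl-5-oxo-1,3-dioxolan-4-yl}propanoic acid | CC(C)(C)[C@H]1O[C@@](Cc2ccc(OCc3ccccc3)c(OC)c2)([C@@H](Cc2ccc(OCC=C)c(OC)c2)C(=O)O)C(=O)O1 | intermediate
14 | (2S,3S)-3-[4-(allyloxy)-3-methoxybenzyl]-2-[4-(benzyloxy)-3-methoxybenzyl]butane-1,2,4-triol | COc1cc(C[C@@](O)(CO)[C@H](CO)Cc2ccc(OCC=C)c(OC)c2)ccc1OCc1ccccc1 | intermediate
15 | (2S,3S)-2-[4-(benzyloxy)-3-methoxybenzyl]-3-(4-hydroxy-3-methoxybenzyl)butane-1,2,4-triol | COc1cc(C[C@@](O)(CO)[C@H](CO)Cc2ccc(O)c(OC)c2)ccc1OCc1ccccc1 | intermediate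
16 | ring B para-quinone methide of 15 (exocyclic double bond at C2, geometry not defined) | COc1cc(C[C@@](O)(CO)[C@H](CO)C=C2C=CC(=O)C(OC)=C2)ccc1OCc1ccccc1 | intermediate
17 | (2S,3R,4S)-4-[4-(benzyloxy)-3-methoxybenzyl]-2-(4-hydroxy-3-methoxyphenyl)-3-(hydroxymethyl)tetrahydrofuran-4-ol | COc1cc(C[C@@]2(O)CO[C@H](c3ccc(O)c(OC)c3)[C@H]2CO)ccc1OCc1ccccc1 | intermediate
18 | (S)-4-benzyl-2-oxazolidinone | O=C1N[C@@H](Cc2ccccc2)CO1 | starting material
19 | bromoacetyl bromide | BrCC(Br)=O | starting material
20 | N-lithio (S)-4-benzyl-2-oxazolidinone | [Li+].O=C1[N-][C@@H](Cc2ccccc2)CO1 | intermediate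
21 | (S)-4-benzyl-3-(bromoacetyl)-2-oxazolidinone | BrCC(=O)N1[C@@H](Cc2ccccc2)COC1=O | intermediate
22 | ring B aryloxyacetyl imide of 17 with the (S)-4-benzyl-2-oxazolidinone | COc1cc(C[C@@]2(O)CO[C@H](c3ccc(OCC(=O)N4[C@@H](Cc5ccccc5)COC4=O)c(OC)c3)[C@H]2CO)ccc1OCc1ccccc1 | intermediate
23 | bis(triethylsilyl) ether of 22 (C4–O and C9–O) | COc1cc(C[C@@]2(O[Si](CC)(CC)CC)CO[C@H](c3ccc(OCC(=O)N4[C@@H](Cc5ccccc5)COC4=O)c(OC)c3)[C@H]2CO[Si](CC)(CC)CC)ccc1OCc1ccccc1 | intermediate
24 | 4-(benzyloxy)-3-methoxybenzaldehyde | COc1cc(C=O)ccc1OCc1ccccc1 | starting material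
25 | Z dibutylboron enolate of 23 | COc1cc(C[C@@]2(O[Si](CC)(CC)CC)CO[C@H](c3ccc(O/C=C(\OB(CCCC)CCCC)N4[C@@H](Cc5ccccc5)COC4=O)c(OC)c3)[C@H]2CO[Si](CC)(CC)CC)ccc1OCc1ccccc1 | intermediate
26 | dibutylboron aldolate of 27 | COc1cc(C[C@@]2(O[Si](CC)(CC)CC)CO[C@H](c3ccc(O[C@H](C(=O)N4[C@@H](Cc5ccccc5)COC4=O)[C@H](OB(CCCC)CCCC)c6ccc(OCc7ccccc7)c(OC)c6)c(OC)c3)[C@H]2CO[Si](CC)(CC)CC)ccc1OCc1ccccc1 | intermediate
27 | syn aldol adduct, (4S)-4-benzyl-3-[(2S,3R)-2-aryloxy-3-(4-benzyloxy-3-methoxyphenyl)-3-hydroxypropanoyl]oxazolidin-2-one with aryl = ring B of the bis(triethylsilyl) core | COc1cc(C[C@@]2(O[Si](CC)(CC)CC)CO[C@H](c3ccc(O[C@H](C(=O)N4[C@@H](Cc5ccccc5)COC4=O)[C@H](O)c6ccc(OCc7ccccc7)c(OC)c6)c(OC)c3)[C@H]2CO[Si](CC)(CC)CC)ccc1OCc1ccccc1 | intermediate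
28 | bis(triethylsilyl) G1,G3-diol (G1 R, G2 R), ring A and ring C benzylated | COc1cc(C[C@@]2(O[Si](CC)(CC)CC)CO[C@H](c3ccc(O[C@H](CO)[C@H](O)c6ccc(OCc7ccccc7)c(OC)c6)c(OC)c3)[C@H]2CO[Si](CC)(CC)CC)ccc1OCc1ccccc1 | intermediate
29 | dibenzyl ether of the target (ring A and ring C phenols benzylated) | COc1cc(C[C@@]2(O)CO[C@H](c3ccc(O[C@H](CO)[C@H](O)c4ccc(OCc5ccccc5)c(OC)c4)c(OC)c3)[C@H]2CO)ccc1OCc1ccccc1 | intermediate
30 | CNP0391650.2 | COc1cc(C[C@@]2(O)CO[C@H](c3ccc(O[C@H](CO)[C@H](O)c4ccc(O)c(OC)c4)c(OC)c3)[C@H]2CO)ccc1O | target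

**Step count and risk**

Total step count: 17.
Longest linear sequence: 15 steps (from 1 through steps 1, 2, 4 to 10 and 12 to 17).

The three steps most likely to fail:

Step 10. Silver oxide is a one-electron oxidant, so the ring B phenoxyl radical may couple to biaryl or diaryl ether dimers instead of disproportionating to the quinone methide. The product phenol may also be oxidised a second time at C2, or the ring may close with poor facial selectivity at C2. The fallback separates oxidation from ring closure and sets out from 15. DDQ (1.05 equiv) in MeOH/CH2Cl2 at 0 °C abstracts hydride from the para-hydroxybenzylic position and the quinone methide is captured by the solvent, giving the benzylic methyl ether F1 as a mixture of C2 epimers, possibly with some 17. Camphorsulfonic acid (cat.) in CH2Cl2 at rt then ionises the para-hydroxybenzylic ether, and the C5 hydroxyl closes the ring under thermodynamic control with loss of methanol. The sequence comes back to the route at 17.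

Step 7. The tetrasubstituted enolate of the carboxylate dianion is hindered and aggregated, so C-alkylation may be slow, the enolate may fragment on warming, and the neighbouring stereocentre may erode the facial control by tert-butyl. The fallback replaces the dianion by an ester monoanion and sets out from 11. Me3SiCHN2 in MeOH/toluene gives the methyl ester F2. Its enolate, formed with LiN(SiMe3)2 (1.1 equiv) in THF at −78 °C, is alkylated with 5 anti to tert-butyl to give the dibenzylated methyl ester F3. LiAlH4 under the conditions of step 8 then reduces ester and dioxolanone together, and the sequence comes back to the route at 14.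

Step 12. Phenoxide or carbonate may attack the imide carbonyls of 21 or 22 instead of displacing bromide, which would cleave the auxiliary or transfer the acyl group to the C9 hydroxyl. The fallback builds the imide by N-acylation instead of O-alkylation and sets out from 17. Methyl bromoacetate with K2CO3 in acetone gives the methyl aryloxyacetate F4, and Et3SiOTf with 2,6-lutidine gives its bis(triethylsilyl) ether F5. LiOH in THF/H2O gives the aryloxyacetic acid F6. Pivaloyl chloride and Et3N in THF at −20 °C give the mixed pivalic anhydride F7, which acylates the lithiated oxazolidinone 20 at −78 °C. The sequence comes back to the route at 23.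

**Further compounds**

F1 | step 10 | (2S,3R)-2-[4-(benzyloxy)-3-methoxybenzyl]-3-[(4-hydroxy-3-methoxyphenyl)(methoxy)methyl]butane-1,2,4-triol, both epimers at the methoxy carbon | COc1cc(C[C@@](O)(CO)[C@H](CO)C(OC)c2ccc(O)c(OC)c2)ccc1OCc1ccccc1
F2 | step 7 | methyl ester of 11 | CC(C)(C)[C@H]1O[C@@H]([C@@H](Cc2ccc(OCC=C)c(OC)c2)C(=O)OC)C(=O)O1
F3 | step 7 | methyl ester of 13 | CC(C)(C)[C@H]1O[C@@](Cc2ccc(OCc3ccccc3)c(OC)c2)([C@@H](Cc2ccc(OCC=C)c(OC)c2)C(=O)OC)C(=O)O1
F4 | step 12 | methyl aryloxyacetate of 17 (ring B oxygen bound to CH2CO2Me) | COc1cc(C[C@@]2(O)CO[C@H](c3ccc(OCC(=O)OC)c(OC)c3)[C@H]2CO)ccc1OCc1ccccc1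
F5 | step 12 | bis(triethylsilyl) ether of F4 | COc1cc(C[C@@]2(O[Si](CC)(CC)CC)CO[C@H](c3ccc(OCC(=O)OC)c(OC)c3)[C@H]2CO[Si](CC)(CC)CC)ccc1OCc1ccccc1
F6 | step 12 | bis(triethylsilyl) aryloxyacetic acid | COc1cc(C[C@@]2(O[Si](CC)(CC)CC)CO[C@H](c3ccc(OCC(=O)O)c(OC)c3)[C@H]2CO[Si](CC)(CC)CC)ccc1OCc1ccccc1
F7 | step 12 | mixed pivalic anhydride of F6 | COc1cc(C[C@@]2(O[Si](CC)(CC)CC)CO[C@H](c3ccc(OCC(=O)OC(=O)C(C)(C)C)c(OC)c3)[C@H]2CO[Si](CC)(CC)CC)ccc1OCc1ccccc1
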